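**Strategy.** Everything rests on cutting C4–C4a of the lower pyran ring (ring C of the epiafzelechin half). C4 is a bare benzylic CH2 beside the carbinol C3, and C4a is the only free carbon ortho to O1 on the lower ring A, because C8 carries the upper flavan. C3–OH and C4 are therefore masked as a terminal epoxide on an open aryl ether that already holds C2 and C3 in their final configurations. A gold-catalysed, strain-releasing 6-endo epoxide–arene cyclization then closes the last ring and unveils the 3-hydroxyl of the 2,3-cis flavan-3-ol in one operation, without touching a stereocentre. The precursor is an aryl 1-aryl-2,3-epoxypropyl ether hung on a 4-arylflavan.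

Key step: step 8

Remark: in step 2 the sense of induction is assigned by analogy with cyclic enones, so the (R)-ligand is taken to give the (2S)-ketone; if the optical rotation of 4 showed the opposite, the ligand antipode would be used and nothing else would change.

Step 1
Reactants: 1 7-hydroxy-4H-chromen-4-one
Product: 2 7-(benzyloxy)-4H-chromen-4-one
Conditions: BnBr, K2CO3, acetone, reflux
Reagents that add atoms: benzyl bromide, BrCc1ccccc1
Why: Williamson ether synthesis at the 7-hydroxyl, the only acidic site, under conditions mild enough to leave the pyranone ring alone.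

Step 2
Reactants: 2 7-(benzyloxy)-4H-chromen-4-one; 3 [4-(benzyloxy)phenyl]boronic acid
Product: 4 (2S)-7-(benzyloxy)-2-[4-(benzyloxy)phenyl]-2,3-dihydro-4H-chromen-4-one
Conditions: Pd(OCOCF3)2 (5 mol %), (R)-t-BuPyOx [(R)-4-tert-butyl-2-(pyridin-2-yl)-4,5-dihydrooxazole] (6 mol %), NH4PF6 (30 mol %), H2O (5 equiv), 3 (2 equiv), ClCH2CH2Cl, 60 °C
Reagents that add atoms: none
Why: Palladium-catalysed asymmetric conjugate addition of an arylboronic acid, in which a cationic aryl complex of divalent palladium inserts the chromone C2=C3 bond and the palladium enolate is protonated, the pyridine–oxazoline ligand fixing the enone face so that C2 should form as S.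

Step 3
Reactants: 4 (2S)-7-(benzyloxy)-2-[4-(benzyloxy)phenyl]-2,3-dihydro-4H-chromen-4-one
Product: 5 (2S,4S)-7-(benzyloxy)-2-[4-(benzyloxy)phenyl]-3,4-dihydro-2H-chromen-4-ol (2,4-cis)
Conditions: NaBH4, MeOH/THF, 0 °C
Reagents that add atoms: none
Why: Borohydride reduction with axial hydride delivery should give the 2,4-cis alcohol (4S), and the C4 configuration is in any case erased on ionization in step 4.

Step 4
Reactants: 5 (2S,4S)-7-(benzyloxy)-2-[4-(benzyloxy)phenyl]-3,4-dihydro-2H-chromen-4-ol; 6 3,5-bis(benzyloxy)phenol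
Product: 7 3,5-bis(benzyloxy)-2-{(2S,4R)-7-(benzyloxy)-2-[4-(benzyloxy)phenyl]-3,4-dihydro-2H-chromen-4-yl}phenol (2,4-trans)
Conditions: Me3SiOTf (10 mol %), 6 (3 equiv), CH2Cl2, −78 → −40 °C
Reagents that add atoms: none
Why: Friedel–Crafts alkylation by the flavan-4-yl cation (stabilized by O1 and the para 7-benzyloxy group), in which the phenol should react at a carbon ortho to its free hydroxyl (less hindered than the carbon between the two benzyloxy groups, and present twice) and quasi-axial attack on the half-chair cation on the face of the axial H-2 sets C4 as R.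

Step 5
Reactants: 8 4-(benzyloxy)benzaldehyde
Product: 9 racemic 1-[4-(benzyloxy)phenyl]prop-2-en-1-ol
Conditions: vinylmagnesium bromide, THF, 0 °C; aqueous NH4Cl
Reagents that add atoms: vinylmagnesium bromide, C=C[Mg]Br
Why: Grignard addition to the aldehyde gives the racemic secondary allylic alcohol needed for resolution.

Step 6
Reactants: 9 racemic 1-[4-(benzyloxy)phenyl]prop-2-en-1-ol
Product: 10 (S)-[4-(benzyloxy)phenyl][(2R)-oxiran-2-yl]methanol (erythro epoxy alcohol)
Conditions: Ti(OiPr)4 (0.2 equiv), L-(+)-DIPT (0.25 equiv), t-BuOOH (0.45 equiv), 4 Å molecular sieves, CH2Cl2, −20 °C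
Reagents that add atoms: tert-butyl hydroperoxide, CC(C)(C)OO
Why: Sharpless kinetic resolution, in which L-(+)-DIPT should epoxidize the (R)-carbinol much faster than its antipode and on the face that gives the erythro product, so the oxirane carbon (future C3, R) is set by the catalyst and the carbinol carbon (S) by selection, the limiting oxidant stopping the reaction before the slow enantiomer is consumed.

Step 7
Reactants: 7 3,5-bis(benzyloxy)-2-{(2S,4R)-7-(benzyloxy)-2-[4-(benzyloxy)phenyl]-3,4-dihydro-2H-chromen-4-yl}phenol; 10 (S)-[4-(benzyloxy)phenyl][(2R)-oxiran-2-yl]methanol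
Product: 11 (2S,4R)-7-(benzyloxy)-2-[4-(benzyloxy)phenyl]-4-[2,4-bis(benzyloxy)-6-{(R)-[4-(benzyloxy)phenyl][(2R)-oxiran-2-yl]methoxy}phenyl]-3,4-dihydro-2H-chromene
Conditions: PPh3, DIAD, toluene, 0 °C → rt
Reagents that add atoms: none
Why: Mitsunobu etherification, in which the phenoxide of 7 displaces the oxyphosphonium in an SN2 step and so inverts the (S)-carbinol to the (R)-configured ether carbon (future C2) while the oxirane is not touched.

Step 8
Reactants: 11 (2S,4R)-7-(benzyloxy)-2-[4-(benzyloxy)phenyl]-4-[2,4-bis(benzyloxy)-6-{(R)-[4-(benzyloxy)phenyl][(2R)-oxiran-2-yl]methoxy}phenyl]-3,4-dihydro-2H-chromene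
Product: 12 (2R,3R)-5,7-bis(benzyloxy)-2-[4-(benzyloxy)phenyl]-8-{(2S,4R)-7-(benzyloxy)-2-[4-(benzyloxy)phenyl]-3,4-dihydro-2H-chromen-4-yl}-3,4-dihydro-2H-chromen-3-ol
Conditions: AuCl3 (5 mol %), AgOTf (15 mol %), ClCH2CH2Cl (0.01 M), 0 °C → rt
Reagents that add atoms: none
Why: Trivalent gold (AuCl3 activated by AgOTf) binds the epoxide oxygen, and the electron-rich carbon C4a (ortho to O1 and O5, para to O7) attacks the terminal epoxide carbon in an SN2-like Friedel–Crafts step; rearomatization and protonation of the gold alkoxide release the 3-hydroxyl. The closest known reaction type is the gold- or acid-catalysed cycloalkylation of aryl glycidyl ethers to chroman-3-ols. The pyran ring closes in the 6-endo-tet mode at the primary carbon, C4–C4a being the new bond, whereas the 5-exo alternative would need attack at the hindered secondary carbon C3. No new stereocentre is formed: C2 (R) and C3 (R) are carried over from 11 because neither the O1–C2 bond nor the C3–O bond is broken, so the threo ether should become the 2,3-cis flavan-3-ol. The step needs regioselectivity for C4a, which is secured because C8, the other carbon ortho to O1, carries the upper unit and C6 cannot reach the tether; high dilution should suppress intermolecular alkylation at C6 and the mild conditions should spare the benzylic O1–C2 bond.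

Step 9
Reactants: 12 (2R,3R)-5,7-bis(benzyloxy)-2-[4-(benzyloxy)phenyl]-8-{(2S,4R)-7-(benzyloxy)-2-[4-(benzyloxy)phenyl]-3,4-dihydro-2H-chromen-4-yl}-3,4-dihydro-2H-chromen-3-ol
Product: 13 (2R,3R)-2-(4-hydroxyphenyl)-8-[(2S,4R)-7-hydroxy-2-(4-hydroxyphenyl)-3,4-dihydro-2H-chromen-4-yl]-3,4-dihydro-2H-chromene-3,5,7-triol
Conditions: H2 (1 atm), Pd(OH)2/C, THF/MeOH, rt
Reagents that add atoms: none
Why: Hydrogenolysis of the five benzyl ethers over Pd(OH)2/C, which should leave the C4–C8 bond, both pyran rings and all four stereocentres unchanged.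

**Compound list**

1 | 7-hydroxy-4H-chromen-4-one | O=c1ccoc2cc(O)ccc12 | starting material
2 | 7-(benzyloxy)-4H-chromen-4-one | O=c1ccoc2cc(OCc3ccccc3)ccc12 | intermediate
3 | [4-(benzyloxy)phenyl]boronic acid | OB(O)c1ccc(OCc2ccccc2)cc1 | starting material
4 | (2S)-7-(benzyloxy)-2-[4-(benzyloxy)phenyl]-2,3-dihydro-4H-chromen-4-one | c5ccccc5COc1ccc([C@@H]2CC(=O)c3ccc(OCc5ccccc5)cc3O2)cc1 | intermediate
5 | (2S,4S)-7-(benzyloxy)-2-[4-(benzyloxy)phenyl]-3,4-dihydro-2H-chromen-4-ol | c5ccccc5COc1ccc([C@@H]2C[C@H](O)c3ccc(OCc5ccccc5)cc3O2)cc1 | intermediate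
6 | 3,5-bis(benzyloxy)phenol | Oc1cc(OCc2ccccc2)cc(OCc2ccccc2)c1 | starting material
7 | 3,5-bis(benzyloxy)-2-{(2S,4R)-7-(benzyloxy)-2-[4-(benzyloxy)phenyl]-3,4-dihydro-2H-chromen-4-yl}phenol | c5ccccc5COc1ccc([C@@H]2C[C@@H](c3c(OCc5ccccc5)cc(OCc5ccccc5)cc3O)c3ccc(OCc5ccccc5)cc3O2)cc1 | intermediate
8 | 4-(benzyloxy)benzaldehyde | O=Cc1ccc(OCc2ccccc2)cc1 | starting material
9 | racemic 1-[4-(benzyloxy)phenyl]prop-2-en-1-ol | C=CC(O)c1ccc(OCc2ccccc2)cc1 | intermediate
10 | (S)-[4-(benzyloxy)phenyl][(2R)-oxiran-2-yl]methanol | O[C@@H](c1ccc(OCc2ccccc2)cc1)[C@H]1CO1 | intermediate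
11 | (2S,4R)-7-(benzyloxy)-2-[4-(benzyloxy)phenyl]-4-[2,4-bis(benzyloxy)-6-{(R)-[4-(benzyloxy)phenyl][(2R)-oxiran-2-yl]methoxy}phenyl]-3,4-dihydro-2H-chromene | c5ccccc5COc1ccc([C@@H]2C[C@@H](c3c(OCc5ccccc5)cc(OCc5ccccc5)cc3O[C@H](c3ccc(OCc5ccccc5)cc3)[C@H]4CO4)c3ccc(OCc5ccccc5)cc3O2)cc1 | intermediate
12 | (2R,3R)-5,7-bis(benzyloxy)-2-[4-(benzyloxy)phenyl]-8-{(2S,4R)-7-(benzyloxy)-2-[4-(benzyloxy)phenyl]-3,4-dihydro-2H-chromen-4-yl}-3,4-dihydro-2H-chromen-3-ol | c5ccccc5COc1ccc([C@@H]2C[C@@H](c3c(OCc5ccccc5)cc(OCc5ccccc5)c4c3O[C@H](c3ccc(OCc5ccccc5)cc3)[C@H](O)C4)c3ccc(OCc5ccccc5)cc3O2)cc1 | intermediate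
13 | (2R,3R)-2-(4-hydroxyphenyl)-8-[(2S,4R)-7-hydroxy-2-(4-hydroxyphenyl)-3,4-dihydro-2H-chromen-4-yl]-3,4-dihydro-2H-chromene-3,5,7-triol | Oc1ccc([C@@H]2C[C@@H](c3c(O)cc(O)c4c3O[C@H](c3ccc(O)cc3)[C@H](O)C4)c3ccc(O)cc3O2)cc1 | target

**Step count.** Total: 9 steps. Longest linear sequence: 7 steps (steps 1–4 and 7–9, from 1).

**Steps most likely to fail**

1. Step 7. The oxyphosphonium of the 4-benzyloxybenzylic carbinol may ionize before the ortho-hindered phenoxide attacks, which would erode the configuration at the future C2 or let the oxirane oxygen participate. The fallback sets out from 9 and 7 and comes back at 11. Re2O7-catalysed 1,3-transposition of 9 gives (E)-3-[4-(benzyloxy)phenyl]prop-2-en-1-ol F1. Sharpless epoxidation (Ti(OiPr)4, L-(+)-DET, t-BuOOH) gives [(2S,3S)-3-[4-(benzyloxy)phenyl]oxiran-2-yl]methanol F2. The caesium phenoxide of 7 (Cs2CO3, DMF) opens F2 at the benzylic carbon with inversion and gives (2S,3R)-3-aryloxy-3-[4-(benzyloxy)phenyl]propane-1,2-diol F3 (aryloxy is the phenoxy residue of 7). 4-Nitrobenzoyl chloride and pyridine at low temperature acylate the primary hydroxyl to give the primary 4-nitrobenzoate F4, and MsCl/Et3N gives the secondary mesylate F5. K2CO3 in MeOH then removes the ester, and the primary alkoxide displaces the mesylate with inversion to give 11. This replaces substitution at an activated carbinol by an epoxide opening and no longer needs 10.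

2. Step 8. The Lewis acid may ionize the benzylic O1–C2 bond (loss of the C2 configuration) or the C4–C8 bond of the upper unit, and the epoxide may alkylate C6 of a second molecule. The fallback sets out from 7 and 8 and comes back at 12. Ethynylmagnesium bromide addition to 8 with Ac2O quench gives racemic 1-[4-(benzyloxy)phenyl]prop-2-yn-1-yl acetate F6. Hydrolysis with immobilised Candida antarctica lipase B (phosphate buffer/MTBE) to about half conversion gives (R)-1-[4-(benzyloxy)phenyl]prop-2-yn-1-ol F7, the enantiomer this lipase prefers when the aryl group is the large substituent. Mitsunobu coupling of F7 with 7 (inversion) gives the (S)-configured aryl propargyl ether F8. Oxidative gold catalysis (Me4tBuXPhosAuNTf2, 2,6-dichloropyridine N-oxide, ClCH2CH2Cl) converts the terminal alkyne into an α-oxo gold carbene that alkylates C4a and gives the (2R)-flavan-3-one F9. LiBH(s-Bu)3 in THF at −78 °C adds hydride trans to the 2-aryl group and gives 12. The same ring is still closed last, at C4–C4a, but without an acid-activated epoxide.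

3. Step 4. The cation may attack the carbon between the two benzyloxy groups instead of a carbon ortho to the hydroxyl, and facial selectivity at C4 may be incomplete. The fallback sets out from 5 and comes back at 7. With excess phloroglucinol (benzene-1,3,5-triol, whose three ring carbons are equivalent) under the same acid catalysis, 5 gives 2-[(2S,4R)-7-(benzyloxy)-2-[4-(benzyloxy)phenyl]-3,4-dihydro-2H-chromen-4-yl]benzene-1,3,5-triol F10 as the only possible regioisomer. BnBr (2 equiv), K2CO3 and DMF then benzylate the unhindered para hydroxyl and one of the two equivalent ortho hydroxyls, which gives 7.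

**Further compounds**

F1 | step 7 | (E)-3-[4-(benzyloxy)phenyl]prop-2-en-1-ol | OC/C=C/c1ccc(OCc2ccccc2)cc1
F2 | step 7 | [(2S,3S)-3-[4-(benzyloxy)phenyl]oxiran-2-yl]methanol | OC[C@@H]1O[C@H]1c1ccc(OCc2ccccc2)cc1
F3 | step 7 | (2S,3R)-3-{3,5-bis(benzyloxy)-2-[(2S,4R)-7-(benzyloxy)-2-[4-(benzyloxy)phenyl]-3,4-dihydro-2H-chromen-4-yl]phenoxy}-3-[4-(benzyloxy)phenyl]propane-1,2-diol | c5ccccc5COc1ccc([C@@H]2C[C@@H](c3c(OCc5ccccc5)cc(OCc5ccccc5)cc3O[C@H](c3ccc(OCc5ccccc5)cc3)[C@@H](O)CO)c3ccc(OCc5ccccc5)cc3O2)cc1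
F4 | step 7 | (2S,3R)-3-{3,5-bis(benzyloxy)-2-[(2S,4R)-7-(benzyloxy)-2-[4-(benzyloxy)phenyl]-3,4-dihydro-2H-chromen-4-yl]phenoxy}-3-[4-(benzyloxy)phenyl]-2-hydroxypropyl 4-nitrobenzoate | c5ccccc5COc1ccc([C@@H]2C[C@@H](c3c(OCc5ccccc5)cc(OCc5ccccc5)cc3O[C@H](c3ccc(OCc5ccccc5)cc3)[C@@H](O)COC(=O)c6ccc(cc6)[N+](=O)[O-])c3ccc(OCc5ccccc5)cc3O2)cc1
F5 | step 7 | (2S,3R)-3-{3,5-bis(benzyloxy)-2-[(2S,4R)-7-(benzyloxy)-2-[4-(benzyloxy)phenyl]-3,4-dihydro-2H-chromen-4-yl]phenoxy}-3-[4-(benzyloxy)phenyl]-2-(methanesulfonyloxy)propyl 4-nitrobenzoate | c5ccccc5COc1ccc([C@@H]2C[C@@H](c3c(OCc5ccccc5)cc(OCc5ccccc5)cc3O[C@H](c3ccc(OCc5ccccc5)cc3)[C@@H](OS(C)(=O)=O)COC(=O)c6ccc(cc6)[N+](=O)[O-])c3ccc(OCc5ccccc5)cc3O2)cc1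
F6 | step 8 | racemic 1-[4-(benzyloxy)phenyl]prop-2-yn-1-yl acetate | CC(=O)OC(C#C)c1ccc(OCc2ccccc2)cc1
F7 | step 8 | (R)-1-[4-(benzyloxy)phenyl]prop-2-yn-1-ol | O[C@@H](c1ccc(OCc2ccccc2)cc1)C#C
F8 | step 8 | (2S,4R)-7-(benzyloxy)-2-[4-(benzyloxy)phenyl]-4-[2,4-bis(benzyloxy)-6-{(1S)-1-[4-(benzyloxy)phenyl]prop-2-yn-1-yloxy}phenyl]-3,4-dihydro-2H-chromene | c5ccccc5COc1ccc([C@@H]2C[C@@H](c3c(OCc5ccccc5)cc(OCc5ccccc5)cc3O[C@H](c3ccc(OCc5ccccc5)cc3)C#C)c3ccc(OCc5ccccc5)cc3O2)cc1
F9 | step 8 | (2R)-5,7-bis(benzyloxy)-2-[4-(benzyloxy)phenyl]-8-[(2S,4R)-7-(benzyloxy)-2-[4-(benzyloxy)phenyl]-3,4-dihydro-2H-chromen-4-yl]-2H-chromen-3(4H)-one | c5ccccc5COc1ccc([C@@H]2C[C@@H](c3c(OCc5ccccc5)cc(OCc5ccccc5)c4c3O[C@H](c3ccc(OCc5ccccc5)cc3)C(=O)C4)c3ccc(OCc5ccccc5)cc3O2)cc1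
F10 | step 4 | 2-[(2S,4R)-7-(benzyloxy)-2-[4-(benzyloxy)phenyl]-3,4-dihydro-2H-chromen-4-yl]benzene-1,3,5-triol | c5ccccc5COc1ccc([C@@H]2C[C@@H](c3c(O)cc(O)cc3O)c3ccc(OCc5ccccc5)cc3O2)cc1
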